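## Analysis of the target

The target, 5,7-dihydroxy-3,8-dimethoxy-2-(4-methoxyphenyl)-6-methyl-4H-chromen-4-one, is a flavone: a benzo-fused 4-pyranone (rings A and C) with a 4-methoxyphenyl group (ring B) at C2. It has no stereocenter, so any stereochemistry in an intermediate is temporary and can be carried as a racemate or a mixture. Ring A is hexasubstituted: C5 carries OH, C6 a methyl group, C7 OH, C8 OCH3, and C4a and C8a are the fusion atoms. Four oxygens on this ring (O1, O5, O7, O8) must be told apart, and the C-methyl must sit exactly between the two free hydroxyls. The sensitive groups are the chelated C5 phenol, the acidic C7 phenol, the easily oxidized ring A, and three methyl ethers (C3, C8, C4') that must survive the step that frees the two phenols. The difficulty is the regiochemistry of ring A, because stepwise substitution of a phloroglucinol-type arene does not readily distinguish C6 from C8 or O5 from O7. The strategy rests on reading C5–C6–C7–C8 (para oxygens at C5 and C8 around C6–CH3 and C7–O) as the four carbons of a 3-alkoxy-4-methylcyclobutenedione, and C4a–C8a as the double bond of a cyclic enol ether that already carries O1. Ring A is then built rather than substituted, and each oxygen arrives differentiated: free OH at C5, isopropyl ether at C7, methyl ether at C8.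

## Retrosynthetic reasoning

**23 back to 22.** The O–alkyl bonds of a C5 benzyl ether and a C7 isopropyl ether are cut last. These are the only non-methyl ethers in 22, so a reagent that removes benzyl and secondary alkyl groups but not methyl groups can free both phenols in one operation. The gain is that the two phenols stay masked through every oxidation.

**22 back to 21 and 19.** The C3–OCH3 group is removed in two stages: the O–CH3 bond (back to flavonol 21), then the C3–O bond (back to flavone 19). C3 is chosen because the C2=C3 bond of 19 is the only enol-ether-like alkene in the molecule and ring A has no free position. The forward reaction must oxygenate C3 without touching ring A, which is why the C5 phenol is capped beforehand.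

**19 back to 15.** No skeletal bond is cut here; only the oxidation level of ring C and one protecting group change. The C2=C3 bond is traced to flavanone 18, the C4 ketone to alcohol 17 and its silyl ether 16, and the C5 benzyl ether to the free phenol 15. This detour is required because the ring-forming step needs C4a–C8a as an isolated enol-ether double bond, so C2, C3 and C4 must be sp3 at that stage.

**15 back to 12 (key disconnection).** The C5–C4a bond of ring A is cut, giving dienylketene 13, which is the open form of cyclobutenone 12 (the former C5–C8 bond of the four-membered ring). Cutting here lets C5, C6, C7 and C8 come with their substituents as one unit. Any other disconnection of a hexasubstituted benzene would need a series of aromatic substitutions with C6/C8 ambiguity. The forward reaction must open the four-membered ring with the enol ether turned toward the ketene and then close the six-membered ring.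

**12 back to 9 and 3.** The C8–C8a bond (quaternary cyclobutenone carbon to C6 of the dihydropyran) and the O–CH3 bond at that carbon are cut. The forward reaction is addition of vinyllithium 10, made from 9, to the more electrophilic carbonyl of dione 3, followed by methylation of alkoxide 11. Because O1 is already bonded to C8a in 9, ring C cannot close the wrong way.

**3 back to 1.** The C6–CH3 bond is cut, leading to squarate 1. One methyl nucleophile adds, and acid turns adduct 2 into the dione.

**9 back to 4 and 5.** The silyl ether goes back to alcohol 8 and this to enone 7. In 7, the O1–C8a and C2–C3 bonds (flavone numbering) are cut in a hetero-Diels–Alder sense to aldehyde 4 and diene 5; the primary cycloadduct 6 loses its acetal and silyl groups on acid treatment. This delivers ring C with the ring B aryl group at C2 and an oxygen at C4 in one step from two commercial materials.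

## Alternatives that were turned down

Alternative 1: Ring C is disconnected at O1–C8a, C4–C4a and O1–C2 into the aryne precursor 3,5-bis(benzyloxy)-4-methyl-2-(trimethylsilyl)phenyl trifluoromethanesulfonate A2 and 2,3-dimethoxy-3-(4-methoxyphenyl)acrylic acid A3.
- Forward key step: a fluoride source releases the aryne from A2. The carboxylate of A3 adds through oxygen at the aryne carbon remote from the benzyloxy group, and the aryl anion attacks the acyl carbon. The resulting ortho-acyl phenoxide closes ring C by conjugate addition and loss of the β-methoxyl, giving 5,7-bis(benzyloxy)-3-methoxy-2-(4-methoxyphenyl)-6-methylchromen-4-one A1.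
- For: it is convergent, and it delivers the flavone oxidation level and the C3 methoxyl at once. On this point it is stronger than the chosen route, which spends steps 8 to 12 on ring C.
- Against: A1 has hydrogen at C8. The C8 methoxyl would have to be added to an electron-rich flavone afterwards, or A2 would have to become a hexasubstituted arene, which is the original ring A problem in another form. Acyl transfer from the fully substituted acryloyl group of A3 next to a benzyloxy substituent is also sterically demanding.
- Comparison: the chosen strategy gives up convergence in ring C but places all four ring A oxygens, differentiated, in the step that makes the ring.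

Alternative 2: Ring A is disconnected at C5–C6, C7–C8 and C5–C4a into 2-methoxy-2-[5-methoxy-6-(4-methoxyphenyl)-4-oxo-4H-pyran-2-yl]acetyl chloride A5 and 1-(triisopropylsilyloxy)prop-1-yne A6.
- Forward key step: an amine base converts A5 into a methoxy(pyranonyl)ketene, which undergoes [2+2] cycloaddition with A6. The cyclobutenone opens, and the new ketene closes on the pyranone carbon next to the carbonyl. The product is 5-hydroxy-3,8-dimethoxy-2-(4-methoxyphenyl)-6-methyl-7-(triisopropylsilyloxy)chromen-4-one A4.
- For: A4 is one desilylation from the target, and it uses the same ring A logic as the chosen route. In the end game it is clearly stronger.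
- Against: three events must succeed in one flask. The alkoxyketene must be formed and captured by A6 before it dimerizes, the [2+2] must have the right regiochemistry, and the electrocyclization must end on the electron-poor, cross-conjugated pyranone double bond. Neither A5, a trisubstituted 4-pyranone with an α-methoxy acid side chain, nor A6 is a stock compound, so both add steps before the key step.
- Comparison: the chosen strategy separates the events. The C8–C8a bond is made by 1,2-addition of a defined organolithium to a defined carbonyl, precursor 12 can be isolated, and the thermal step closes onto an electron-rich enol ether. The price is a longer finish.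

Alternative 3: Ring C is disconnected at C4a–C4, C4–C3 and O1–C2 into 3,5-bis(benzyloxy)-2-iodo-6-methoxy-4-methylphenol A8, a one-carbon carbonyl unit and 4-ethynylanisole A9.
- Forward key step: a carbonylative Sonogashira coupling joins the aryl iodide A8, the carbonyl carbon and the terminal alkyne A9. The C8a hydroxyl then adds to the ynone in the six-membered mode, giving 5,7-bis(benzyloxy)-8-methoxy-2-(4-methoxyphenyl)-6-methylchromen-4-one A7.
- For: it is modular, A9 is a simple commercial alkyne, and ring C forms directly at the flavone oxidation level. In that respect it is better than the chosen route.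
- Against: all the difficulty moves into A8, a hexasubstituted benzene whose four oxygens must be differentiated by stepwise aromatic chemistry. The iodide of A8 is flanked on both sides, which slows the coupling with A9. Five-membered closure to an aurone competes with flavone formation. A7 still lacks the C3 oxygen, so the end game is no shorter.
- Comparison: the chosen strategy answers the ring A question, which this alternative leaves open. In return it needs more oxidation-level changes in ring C.

Key step: step 6

Remark on the chemistry: the target is achiral, so all chiral intermediates are used as racemates, and "cis" refers only to the relative configuration at C2 and C4, both of which are removed later. The C4 oxygen is protected as a triisopropylsilyl ether because silicon-bound methyl groups would compete for the alkyllithium base in the C6 lithiation.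

## Route

Step 1
Reactants: 1 diisopropyl squarate
Product: 3 3-isopropoxy-4-methylcyclobut-3-ene-1,2-dione, via hydroxy adduct 2 (not isolated)
Conditions: MeLi, THF, −78 °C; then conc. aq. HCl, CH2Cl2, rt
Reagents that add atoms: methyllithium, [Li]C
Why: 1,2-Addition of the organolithium to one carbonyl of the squarate stops at the mono-adduct at low temperature; acid then ionizes the tertiary carbinol and expels isopropanol from the vinylogous position to give the 3-alkoxy-4-alkylcyclobutenedione (standard squarate alkylation).

Step 2
Reactants: 4 4-methoxybenzaldehyde; 5 trans-1-methoxy-3-(trimethylsilyloxy)buta-1,3-diene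
Product: 7 2-(4-methoxyphenyl)-2,3-dihydro-4H-pyran-4-one (racemic), via cycloadduct 6 (not isolated)
Conditions: ZnCl2 (cat.), THF, rt; then TFA, CH2Cl2, 0 °C
Reagents that add atoms: none
Why: Lewis-acid-catalysed hetero-Diels–Alder reaction; the nucleophilic CH2 terminus of the diene bonds to the aldehyde carbon, and acid then removes methanol and the silyl group to reveal the enone. The C2 stereocenter forms as a racemate.

Step 3
Reactants: 7 2-(4-methoxyphenyl)-2,3-dihydro-4H-pyran-4-one
Product: 8 cis-2-(4-methoxyphenyl)-3,4-dihydro-2H-pyran-4-ol (racemic)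
Conditions: NaBH4, CeCl3·7H2O, MeOH, −78 → −20 °C
Reagents that add atoms: none
Why: Luche 1,2-reduction of the vinylogous ester carbonyl; hydride should enter axially on the half-chair with the aryl group pseudo-equatorial, giving the cis alcohol. The configuration at C4 has no consequence later.

Step 4
Reactants: 8 cis-2-(4-methoxyphenyl)-3,4-dihydro-2H-pyran-4-ol
Product: 9 cis-2-(4-methoxyphenyl)-4-(triisopropylsilyloxy)-3,4-dihydro-2H-pyran
Conditions: TIPSOTf, 2,6-lutidine, CH2Cl2, −78 → 0 °C
Reagents that add atoms: triisopropylsilyl trifluoromethanesulfonate, CC(C)[Si](OS(=O)(=O)C(F)(F)F)(C(C)C)C(C)C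
Why: Silylation of a secondary allylic alcohol under buffered conditions, which avoids allylic ionization of the acid-sensitive enol ether; the bulky silyl ether tolerates alkyllithium bases.

Step 5
Reactants: 9 cis-2-(4-methoxyphenyl)-4-(triisopropylsilyloxy)-3,4-dihydro-2H-pyran; 3 3-isopropoxy-4-methylcyclobut-3-ene-1,2-dione
Product: 12 3-isopropoxy-4-methoxy-2-methyl-4-[cis-2-(4-methoxyphenyl)-4-(triisopropylsilyloxy)-3,4-dihydro-2H-pyran-6-yl]cyclobut-2-en-1-one (racemic; both epimers at the cyclobutenone carbon), via vinyllithium 10 (not isolated), via lithium alkoxide 11 (not isolated)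
Conditions: t-BuLi, THF/pentane, −78 → 0 °C; then 3, THF, −78 °C; then MeOTf, −78 → 0 °C
Reagents that add atoms: methyl trifluoromethanesulfonate, COS(=O)(=O)C(F)(F)F
Why: Oxygen-directed vinylic lithiation of the cyclic enol ether at C6, then 1,2-addition to the carbonyl of 3 next to the isopropoxy-bearing carbon (the other carbonyl is deactivated as a vinylogous ester), and O-methylation of the tertiary lithium alkoxide in the same flask, which fixes the future C8 methoxyl. Excess base is consumed by THF during the warm-up to 0 °C before 3 is added. The new quaternary center is uncontrolled, which does not matter because it becomes sp2 in step 6.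

Step 6
Reactants: 12 3-isopropoxy-4-methoxy-2-methyl-4-[cis-2-(4-methoxyphenyl)-4-(triisopropylsilyloxy)-3,4-dihydro-2H-pyran-6-yl]cyclobut-2-en-1-one
Product: 15 cis-7-isopropoxy-8-methoxy-2-(4-methoxyphenyl)-6-methyl-4-(triisopropylsilyloxy)chroman-5-ol (racemic), via dienylketene 13 (not isolated), via cyclohexadienone 14 (not isolated)
Conditions: toluene (degassed), 110 °C, Ar
Reagents that add atoms: none
Why: Heating 12 causes conrotatory four-electron opening of the cyclobutenone; the donor methoxyl on the quaternary carbon rotates outward, so the dihydropyranyl group turns inward and lies next to the ketene in 13, and both epimers of 12 converge. Thermal disrotatory six-electron electrocyclization then joins the ketene carbon (C5) to the enol-ether β-carbon (C4a) and closes the six-membered carbocyclic ring A as cyclohexa-2,4-dienone 14. Enolization of 14, driven by aromatization, gives phenol 15 with free OH at C5, methyl at C6, isopropoxy at C7 and methoxy at C8. The closest known reaction type is the thermal rearrangement of 4-alkenyl- and 4-(dihydropyranyl)-4-alkoxycyclobutenones to phenols and chromans (Moore rearrangement). The only new stereocenter, C4a in 14, is transient and is erased on tautomerization, and the cis C2/C4 relationship is untouched. The step needs torquoselective ring opening, which the 4-methoxy donor provides, and a single closure regiochemistry, which is guaranteed because O1–C8a and C8–C8a already exist and only one alkene terminus is within reach of the ketene. Neutral, oxygen-free, non-nucleophilic conditions keep the ketene from being trapped and protect the silyl ether and the electron-rich phenol.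

Step 7
Reactants: 15 cis-7-isopropoxy-8-methoxy-2-(4-methoxyphenyl)-6-methyl-4-(triisopropylsilyloxy)chroman-5-ol
Product: 16 cis-5-(benzyloxy)-7-isopropoxy-8-methoxy-2-(4-methoxyphenyl)-6-methyl-4-(triisopropylsilyloxy)chroman
Conditions: BnBr, K2CO3, Bu4NI (cat.), DMF, 50 °C
Reagents that add atoms: benzyl bromide, BrCc1ccccc1
Why: Williamson etherification of the only free hydroxyl; capping the para-methoxyphenol protects ring A from oxidation to a quinone in steps 9 to 11, and a primary benzylic halide can still reach the hindered oxygen.

Step 8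
Reactants: 16 cis-5-(benzyloxy)-7-isopropoxy-8-methoxy-2-(4-methoxyphenyl)-6-methyl-4-(triisopropylsilyloxy)chroman
Product: 17 cis-5-(benzyloxy)-7-isopropoxy-8-methoxy-2-(4-methoxyphenyl)-6-methylchroman-4-ol
Conditions: TBAF, THF, 0 °C → rt; then H2O
Reagents that add atoms: none
Why: Fluoride cleavage of the silyl ether; no other group is fluoride-labile.

Step 9
Reactants: 17 cis-5-(benzyloxy)-7-isopropoxy-8-methoxy-2-(4-methoxyphenyl)-6-methylchroman-4-ol
Product: 18 5-(benzyloxy)-7-isopropoxy-8-methoxy-2-(4-methoxyphenyl)-6-methylchroman-4-one (racemic)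
Conditions: Dess–Martin periodinane, NaHCO3, CH2Cl2, rt
Reagents that add atoms: none
Why: Dess–Martin oxidation of a secondary benzylic alcohol; the buffered, non-basic medium avoids retro-oxa-Michael opening of the flavanone, and ring A has no free phenol to be oxidized.

Step 10
Reactants: 18 5-(benzyloxy)-7-isopropoxy-8-methoxy-2-(4-methoxyphenyl)-6-methylchroman-4-one
Product: 19 5-(benzyloxy)-7-isopropoxy-8-methoxy-2-(4-methoxyphenyl)-6-methyl-4H-chromen-4-one
Conditions: I2 (cat.), DMSO, 120 °C
Reagents that add atoms: none
Why: Iodine-catalysed dehydrogenation of a flavanone to a flavone (α-iodination through the enol, loss of HI, reoxidation of HI by DMSO); this also removes the last stereocenter.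

Step 11
Reactants: 19 5-(benzyloxy)-7-isopropoxy-8-methoxy-2-(4-methoxyphenyl)-6-methyl-4H-chromen-4-one
Product: 21 5-(benzyloxy)-3-hydroxy-7-isopropoxy-8-methoxy-2-(4-methoxyphenyl)-6-methyl-4H-chromen-4-one, via epoxide 20 (not isolated)
Conditions: DMDO, acetone/CH2Cl2, 0 °C; then p-TsOH (cat.), CH2Cl2, rt
Reagents that add atoms: dimethyldioxirane, CC1(C)OO1
Why: Dioxirane epoxidation of the enol-ether-like C2=C3 bond of a 5-O-protected flavone, then acid-catalysed opening of the 2,3-epoxide and tautomerization to the flavonol; ring A is fully substituted and offers no competing site.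

Step 12
Reactants: 21 5-(benzyloxy)-3-hydroxy-7-isopropoxy-8-methoxy-2-(4-methoxyphenyl)-6-methyl-4H-chromen-4-one
Product: 22 5-(benzyloxy)-7-isopropoxy-3,8-dimethoxy-2-(4-methoxyphenyl)-6-methyl-4H-chromen-4-one
Conditions: MeI, K2CO3, acetone, reflux
Reagents that add atoms: iodomethane, CI
Why: Williamson methylation of the only free hydroxyl, the acidic C3 enol of the flavonol.

Step 13
Reactants: 22 5-(benzyloxy)-7-isopropoxy-3,8-dimethoxy-2-(4-methoxyphenyl)-6-methyl-4H-chromen-4-one
Product: 23 5,7-dihydroxy-3,8-dimethoxy-2-(4-methoxyphenyl)-6-methyl-4H-chromen-4-one (CNP0145432.0)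
Conditions: BCl3, pentamethylbenzene, CH2Cl2, −78 → 0 °C; then MeOH, aq. work-up
Reagents that add atoms: none
Why: Lewis-acid dealkylation: boron chelated between the C4 carbonyl and O5 removes the peri benzyl group quickly, and the secondary isopropyl ether at C7 ionizes much more readily than a methyl ether, so the three methoxyls should remain at low temperature. Pentamethylbenzene traps the benzyl cation and keeps it off ring B.

## Compound list

1 | diisopropyl squarate (3,4-diisopropoxycyclobut-3-ene-1,2-dione) | CC(C)OC1=C(OC(C)C)C(=O)C1=O | starting material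
2 | 4-hydroxy-2,3-diisopropoxy-4-methylcyclobut-2-en-1-one (racemic, formed in situ) | CC(C)OC1=C(OC(C)C)C(C)(O)C1=O | intermediate
3 | 3-isopropoxy-4-methylcyclobut-3-ene-1,2-dione | CC1=C(OC(C)C)C(=O)C1=O | intermediate
4 | 4-methoxybenzaldehyde | COc1ccc(C=O)cc1 | starting material
5 | trans-1-methoxy-3-(trimethylsilyloxy)buta-1,3-diene (Danishefsky diene) | CO/C=C/C(=C)O[Si](C)(C)C | starting material
6 | 6-methoxy-2-(4-methoxyphenyl)-4-(trimethylsilyloxy)-3,6-dihydro-2H-pyran (mixture of diastereomers, formed in situ) | COC1C=C(O[Si](C)(C)C)CC(c2ccc(OC)cc2)O1 | intermediate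
7 | 2-(4-methoxyphenyl)-2,3-dihydro-4H-pyran-4-one (racemic) | O=C1C=COC(c2ccc(OC)cc2)C1 | intermediate
8 | cis-2-(4-methoxyphenyl)-3,4-dihydro-2H-pyran-4-ol (racemic, one enantiomer drawn) | C1=C[C@@H](O)C[C@@H](c2ccc(OC)cc2)O1 | intermediate
9 | cis-2-(4-methoxyphenyl)-4-(triisopropylsilyloxy)-3,4-dihydro-2H-pyran (racemic) | C1=C[C@@H](O[Si](C(C)C)(C(C)C)C(C)C)C[C@@H](c2ccc(OC)cc2)O1 | intermediate
10 | cis-6-lithio-2-(4-methoxyphenyl)-4-(triisopropylsilyloxy)-3,4-dihydro-2H-pyran (formed in situ) | [Li]C1=C[C@@H](O[Si](C(C)C)(C(C)C)C(C)C)C[C@@H](c2ccc(OC)cc2)O1 | intermediate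
11 | lithium alkoxide of 4-hydroxy-3-isopropoxy-2-methyl-4-[cis-2-(4-methoxyphenyl)-4-(triisopropylsilyloxy)-3,4-dihydro-2H-pyran-6-yl]cyclobut-2-en-1-one (formed in situ) | O=C1C(C)=C(OC(C)C)C1(O[Li])C1=C[C@@H](O[Si](C(C)C)(C(C)C)C(C)C)C[C@@H](c2ccc(OC)cc2)O1 | intermediate
12 | 3-isopropoxy-4-methoxy-2-methyl-4-[cis-2-(4-methoxyphenyl)-4-(triisopropylsilyloxy)-3,4-dihydro-2H-pyran-6-yl]cyclobut-2-en-1-one (racemic, epimers at the cyclobutenone carbon) | O=C1C(C)=C(OC(C)C)C1(OC)C1=C[C@@H](O[Si](C(C)C)(C(C)C)C(C)C)C[C@@H](c2ccc(OC)cc2)O1 | intermediate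
13 | (3Z)-3-isopropoxy-4-methoxy-2-methyl-4-[cis-2-(4-methoxyphenyl)-4-(triisopropylsilyloxy)-3,4-dihydro-2H-pyran-6-yl]buta-1,3-dien-1-one (dienylketene, formed in situ) | O=C=C(C)/C(OC(C)C)=C(OC)\C1=C[C@@H](O[Si](C(C)C)(C(C)C)C(C)C)C[C@@H](c2ccc(OC)cc2)O1 | intermediate
14 | 2,4-cis-7-isopropoxy-8-methoxy-2-(4-methoxyphenyl)-6-methyl-4-(triisopropylsilyloxy)-2,3,4,4a-tetrahydro-5H-chromen-5-one (C4a epimers, formed in situ) | COc1ccc([C@@H]2C[C@H](O[Si](C(C)C)(C(C)C)C(C)C)C3C(=O)C(C)=C(OC(C)C)C(OC)=C3O2)cc1 | intermediate
15 | cis-7-isopropoxy-8-methoxy-2-(4-methoxyphenyl)-6-methyl-4-(triisopropylsilyloxy)chroman-5-ol (racemic) | COc1ccc([C@@H]2C[C@H](O[Si](C(C)C)(C(C)C)C(C)C)c3c(O)c(C)c(OC(C)C)c(OC)c3O2)cc1 | intermediate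
16 | cis-5-(benzyloxy)-7-isopropoxy-8-methoxy-2-(4-methoxyphenyl)-6-methyl-4-(triisopropylsilyloxy)chroman (racemic) | COc1ccc([C@@H]2C[C@H](O[Si](C(C)C)(C(C)C)C(C)C)c3c(OCc4ccccc4)c(C)c(OC(C)C)c(OC)c3O2)cc1 | intermediate
17 | cis-5-(benzyloxy)-7-isopropoxy-8-methoxy-2-(4-methoxyphenyl)-6-methylchroman-4-ol (racemic) | COc1ccc([C@@H]2C[C@H](O)c3c(OCc4ccccc4)c(C)c(OC(C)C)c(OC)c3O2)cc1 | intermediate
18 | 5-(benzyloxy)-7-isopropoxy-8-methoxy-2-(4-methoxyphenyl)-6-methylchroman-4-one (racemic) | COc1ccc(C2CC(=O)c3c(OCc4ccccc4)c(C)c(OC(C)C)c(OC)c3O2)cc1 | intermediate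
19 | 5-(benzyloxy)-7-isopropoxy-8-methoxy-2-(4-methoxyphenyl)-6-methyl-4H-chromen-4-one | COc1ccc(-c2cc(=O)c3c(OCc4ccccc4)c(C)c(OC(C)C)c(OC)c3o2)cc1 | intermediate
20 | 2,3-epoxide of 19: 5-(benzyloxy)-2,3-epoxy-7-isopropoxy-8-methoxy-2-(4-methoxyphenyl)-6-methylchroman-4-one (racemic, formed in situ) | O=C1C2OC2(c2ccc(OC)cc2)Oc2c(OC)c(OC(C)C)c(C)c(OCc3ccccc3)c21 | intermediate
21 | 5-(benzyloxy)-3-hydroxy-7-isopropoxy-8-methoxy-2-(4-methoxyphenyl)-6-methyl-4H-chromen-4-one | COc1ccc(-c2oc3c(OC)c(OC(C)C)c(C)c(OCc4ccccc4)c3c(=O)c2O)cc1 | intermediate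
22 | 5-(benzyloxy)-7-isopropoxy-3,8-dimethoxy-2-(4-methoxyphenyl)-6-methyl-4H-chromen-4-one | COc1ccc(-c2oc3c(OC)c(OC(C)C)c(C)c(OCc4ccccc4)c3c(=O)c2OC)cc1 | intermediate
23 | 5,7-dihydroxy-3,8-dimethoxy-2-(4-methoxyphenyl)-6-methyl-4H-chromen-4-one (CNP0145432.0) | COc1ccc(-c2oc3c(OC)c(O)c(C)c(O)c3c(=O)c2OC)cc1 | target

## Step count and least certain steps

Total step count: 13. Longest linear sequence: 12 steps (steps 2 to 13, from 4 and 5); step 1 is a one-step branch that joins at step 5.

**Step 6 (key step).** The most likely problem is loss of the C4 silyloxy group from the product under the thermolysis conditions. Once the C5 phenol has formed, the C4 oxygen is ortho-benzylic to it and can leave through an ortho-quinone methide. The para-methoxyphenol may also be oxidized by air, and the ketene may be intercepted by adventitious nucleophiles.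

Fallback: setting out from 12, the silyl ether is cleaved with buffered fluoride (TBAF/AcOH, THF) to give 4-[cis-4-hydroxy-2-(4-methoxyphenyl)-3,4-dihydro-2H-pyran-6-yl]-3-isopropoxy-4-methoxy-2-methylcyclobut-2-en-1-one F1. The allylic alcohol is oxidized with MnO2 in CH2Cl2 to 6-(2-isopropoxy-1-methoxy-3-methyl-4-oxocyclobut-2-en-1-yl)-2-(4-methoxyphenyl)-2,3-dihydro-4H-pyran-4-one F2. Heating F2 in toluene should give the same ring opening and six-electron closure, now ending on the α-carbon of a vinylogous ester. The expected product is 5-hydroxy-7-isopropoxy-8-methoxy-2-(4-methoxyphenyl)-6-methylchroman-4-one F3, whose phenol is hydrogen-bonded to the C4 ketone and which has no benzylic leaving group. Dehydrogenation with I2 in DMSO gives 5-hydroxy-7-isopropoxy-8-methoxy-2-(4-methoxyphenyl)-6-methyl-4H-chromen-4-one F4, and benzylation (BnBr, K2CO3, DMF) returns to the route at 19.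

**Step 5.** The most likely problem is competing deprotonation by the alkyllithium at the benzylic C2–H next to the ring oxygen, or ortho to the aryl methoxyl, instead of at the vinylic C6–H. Residual base may also add to dione 3.

Fallback: setting out from 9, benzenesulfinic acid is added across the enol ether (CH2Cl2, rt) to give 4,6-cis-6-(4-methoxyphenyl)-2-(phenylsulfonyl)-4-(triisopropylsilyloxy)tetrahydro-2H-pyran F5. Its α-sulfonyl proton is by far the most acidic in the molecule, so n-butyllithium (THF, −78 °C) deprotonates only there. Addition of the anion to 3 and O-methylation with MeOTf give 3-isopropoxy-4-methoxy-2-methyl-4-[6-(4-methoxyphenyl)-2-(phenylsulfonyl)-4-(triisopropylsilyloxy)tetrahydro-2H-pyran-2-yl]cyclobut-2-en-1-one F6. Elimination of benzenesulfinic acid with DBU restores the enol ether and returns to the route at 12.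

**Step 11.** The most likely problem is poor chemoselectivity of the dioxirane: slow epoxidation of the hindered, carbonyl-conjugated C2=C3 bond, with competing C–H oxidation at the benzyl or isopropyl ether.

Fallback: setting out from 19, C3 is lithiated with LiN(iPr)2 (THF, −78 °C) and the anion is quenched with B(OMe)3 to give 5-(benzyloxy)-3-(dimethoxyboryl)-7-isopropoxy-8-methoxy-2-(4-methoxyphenyl)-6-methyl-4H-chromen-4-one F7. Oxidation of the carbon–boron bond with H2O2/AcOH returns to the route at 21.

**Step 13.** The most likely problem is over-dealkylation: a methyl ether at C3 or C8 may be lost by boron chelation to the neighbouring oxygen. Ring B may also be alkylated by the released cations.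

Fallback: setting out from 22, the benzyl ether is removed by hydrogenolysis (H2, Pd/C (palladium metal on carbon), EtOAc) to give 5-hydroxy-7-isopropoxy-3,8-dimethoxy-2-(4-methoxyphenyl)-6-methyl-4H-chromen-4-one F8. The isopropyl ether is then cleaved with HBr in acetic acid at room temperature, where a secondary alkyl ether ionizes and a methyl ether does not, arriving at 23.

## Further compounds

F1 | step 6 | 4-[cis-4-hydroxy-2-(4-methoxyphenyl)-3,4-dihydro-2H-pyran-6-yl]-3-isopropoxy-4-methoxy-2-methylcyclobut-2-en-1-one | O=C1C(C)=C(OC(C)C)C1(OC)C1=C[C@@H](O)C[C@@H](c2ccc(OC)cc2)O1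
F2 | step 6 | 6-(2-isopropoxy-1-methoxy-3-methyl-4-oxocyclobut-2-en-1-yl)-2-(4-methoxyphenyl)-2,3-dihydro-4H-pyran-4-one | O=C1C(C)=C(OC(C)C)C1(OC)C1=CC(=O)CC(c2ccc(OC)cc2)O1
F3 | step 6 | 5-hydroxy-7-isopropoxy-8-methoxy-2-(4-methoxyphenyl)-6-methylchroman-4-one | COc1ccc(C2CC(=O)c3c(O)c(C)c(OC(C)C)c(OC)c3O2)cc1
F4 | step 6 | 5-hydroxy-7-isopropoxy-8-methoxy-2-(4-methoxyphenyl)-6-methyl-4H-chromen-4-one | COc1ccc(-c2cc(=O)c3c(O)c(C)c(OC(C)C)c(OC)c3o2)cc1
F5 | step 5 | 4,6-cis-6-(4-methoxyphenyl)-2-(phenylsulfonyl)-4-(triisopropylsilyloxy)tetrahydro-2H-pyran | O=S(=O)(c1ccccc1)C1C[C@@H](O[Si](C(C)C)(C(C)C)C(C)C)C[C@@H](c2ccc(OC)cc2)O1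
F6 | step 5 | 3-isopropoxy-4-methoxy-2-methyl-4-[6-(4-methoxyphenyl)-2-(phenylsulfonyl)-4-(triisopropylsilyloxy)tetrahydro-2H-pyran-2-yl]cyclobut-2-en-1-one | O=C1C(C)=C(OC(C)C)C1(OC)C1(S(=O)(=O)c2ccccc2)C[C@@H](O[Si](C(C)C)(C(C)C)C(C)C)C[C@@H](c2ccc(OC)cc2)O1
F7 | step 11 | 5-(benzyloxy)-3-(dimethoxyboryl)-7-isopropoxy-8-methoxy-2-(4-methoxyphenyl)-6-methyl-4H-chromen-4-one | COB(OC)c1c(-c2ccc(OC)cc2)oc2c(OC)c(OC(C)C)c(C)c(OCc3ccccc3)c2c1=O
F8 | step 13 | 5-hydroxy-7-isopropoxy-3,8-dimethoxy-2-(4-methoxyphenyl)-6-methyl-4H-chromen-4-one | COc1ccc(-c2oc3c(OC)c(OC(C)C)c(C)c(O)c3c(=O)c2OC)cc1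
A1 | alternative 1 | 5,7-bis(benzyloxy)-3-methoxy-2-(4-methoxyphenyl)-6-methylchromen-4-one | COc1ccc(-c2oc3cc(OCc4ccccc4)c(C)c(OCc4ccccc4)c3c(=O)c2OC)cc1
A2 | alternative 1 | 3,5-bis(benzyloxy)-4-methyl-2-(trimethylsilyl)phenyl trifluoromethanesulfonate | C[Si](C)(C)c1c(OS(=O)(=O)C(F)(F)F)cc(OCc2ccccc2)c(C)c1OCc1ccccc1
A3 | alternative 1 | 2,3-dimethoxy-3-(4-methoxyphenyl)acrylic acid | COC(C(=O)O)=C(OC)c1ccc(OC)cc1
A4 | alternative 2 | 5-hydroxy-3,8-dimethoxy-2-(4-methoxyphenyl)-6-methyl-7-(triisopropylsilyloxy)chromen-4-one | COc1ccc(-c2oc3c(OC)c(O[Si](C(C)C)(C(C)C)C(C)C)c(C)c(O)c3c(=O)c2OC)cc1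
A5 | alternative 2 | 2-methoxy-2-[5-methoxy-6-(4-methoxyphenyl)-4-oxo-4H-pyran-2-yl]acetyl chloride | COC(C(=O)Cl)c1cc(=O)c(OC)c(-c2ccc(OC)cc2)o1
A6 | alternative 2 | 1-(triisopropylsilyloxy)prop-1-yne | CC#CO[Si](C(C)C)(C(C)C)C(C)C
A7 | alternative 3 | 5,7-bis(benzyloxy)-8-methoxy-2-(4-methoxyphenyl)-6-methylchromen-4-one | COc1ccc(-c2cc(=O)c3c(OCc4ccccc4)c(C)c(OCc4ccccc4)c(OC)c3o2)cc1
A8 | alternative 3 | 3,5-bis(benzyloxy)-2-iodo-6-methoxy-4-methylphenol | COc1c(O)c(I)c(OCc2ccccc2)c(C)c1OCc1ccccc1
A9 | alternative 3 | 4-ethynylanisole | C#Cc1ccc(OC)cc1
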